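**Plan**

- Retrosynthetic cuts, in order: the C6–OOH bond (hydroperoxide displaces a C6 sulfonate with inversion, so the precursor is the 6R alcohol), the C4 carbinol back to a ketone, the C5–C6 bond (methyl-ketone aldol with methacrolein), the C4–CH3 bond and the C–H oxidation of a prenyl methyl group, the C1–O ether bond, and last the lactone bonds of the coumarin.
- Feature used: counting the side chain from C1 (the OCH2 carbon) to C8, the methylene C5 lies between the oxygen-bearing carbons C4 and C6, and C6 also holds the isopropenyl unit (C7=C8 and the C7 methyl). This is the skeleton of methacrolein joined to the methyl group of a C4 methyl ketone.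
- Forward order: the pyranone ring of the coumarin is closed first (the only ring made). The chain is then grown on O4 by O-prenylation, allylic oxidation, methyl addition and oxidation to the C4 methyl ketone. The aldol joins C5–C6, and the rest is functional-group work.
- Stereochemistry: C6 comes from the isopinocampheyl ligands on boron (6R) and is inverted to 6S in the SN2 step. C4 (4S) comes from a reagent-controlled oxazaborolidine reduction. The E alkene comes from the selectivity of the SeO2 oxidation.

Key step: step 6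

Remark on the chemistry: the route assumes the usual sense of induction of methyl-ketone diisopinocampheylboron enolates (reagent from (+)-α-pinene, Re-face attack on the aldehyde). The C6 configuration of 13 should be checked by Mosher ester analysis before going on; the antipodal reagent is the remedy if it proves opposite.

**Route**

Step 1
Reactants: 1 1-(2-hydroxy-6-methylphenyl)ethanone; 2 diethyl carbonate
Product: 4 4-hydroxy-5-methyl-2H-chromen-2-one, via ethyl 3-(2-hydroxy-6-methylphenyl)-3-oxopropanoate 3 (not isolated)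
Conditions: NaH (4 equiv), toluene, 110 °C; then aq. HCl
Reagents that add atoms: none
Why: Claisen condensation of the ketone enolate with diethyl carbonate gives the β-keto ester 3, whose ester is captured by the neighbouring phenoxide to close the pyranone ring, the standard 4-hydroxycoumarin synthesis from 2-hydroxyacetophenones.

Step 2
Reactants: 4 4-hydroxy-5-methyl-2H-chromen-2-one; 5 3-methylbut-2-en-1-ol (prenol)
Product: 6 5-methyl-4-[(3-methylbut-2-en-1-yl)oxy]-2H-chromen-2-one
Conditions: PPh3, DIAD, THF, 0 °C to rt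
Reagents that add atoms: none
Why: Mitsunobu etherification alkylates the acidic enol (pKa about 4) on oxygen through the alkoxyphosphonium ion of the primary allylic alcohol, which avoids the C3-alkylation that allylic halides tend to give with 4-hydroxycoumarins.

Step 3
Reactants: 6 5-methyl-4-[(3-methylbut-2-en-1-yl)oxy]-2H-chromen-2-one
Product: 7 (2E)-2-methyl-4-[(5-methyl-2-oxo-2H-chromen-4-yl)oxy]but-2-enal
Conditions: SeO2 (1.3 equiv), 1,4-dioxane, 80 °C
Reagents that add atoms: selenium dioxide, O=[Se]=O
Why: Riley oxidation (ene reaction, then [2,3]-sigmatropic shift) attacks the methyl group trans to the chain at the more substituted alkene carbon, as with prenyl and geranyl esters, so the E-enal should result; 80 °C is well below the temperature at which 4-allyloxycoumarins undergo Claisen rearrangement.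

Step 4
Reactants: 7 (2E)-2-methyl-4-[(5-methyl-2-oxo-2H-chromen-4-yl)oxy]but-2-enal
Product: 8 4-{[(2E)-4-hydroxy-3-methylpent-2-en-1-yl]oxy}-5-methyl-2H-chromen-2-one (racemic at the carbinol carbon)
Conditions: MeMgBr (1.1 equiv), THF, −78 °C; aq. NH4Cl
Reagents that add atoms: methylmagnesium bromide, C[Mg]Br
Why: Grignard 1,2-addition to the aldehyde at −78 °C is much faster than attack at the enal β-carbon or at the vinylogous carbonate of the coumarin; the new carbinol centre is racemic and is erased in step 5.

Step 5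
Reactants: 8 4-{[(2E)-4-hydroxy-3-methylpent-2-en-1-yl]oxy}-5-methyl-2H-chromen-2-one
Product: 9 (3E)-3-methyl-5-[(5-methyl-2-oxo-2H-chromen-4-yl)oxy]pent-3-en-2-one
Conditions: Dess–Martin periodinane, CH2Cl2, 0 °C to rt
Reagents that add atoms: none
Why: Dess–Martin oxidation of the secondary allylic alcohol under near-neutral conditions should give the enone without moving the E double bond or cleaving the allylic enol ether.

Step 6
Reactants: 9 (3E)-3-methyl-5-[(5-methyl-2-oxo-2H-chromen-4-yl)oxy]pent-3-en-2-one; 10 methacrolein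
Product: 13 4-{[(2E,6R)-6-hydroxy-3,7-dimethyl-4-oxoocta-2,7-dien-1-yl]oxy}-5-methyl-2H-chromen-2-one, via diisopinocampheylboron dienolate 11 (not isolated), via diisopinocampheylboron aldolate 12 (not isolated)
Conditions: (−)-Ipc2BCl (1.5 equiv), Et3N (2 equiv), Et2O–CH2Cl2, 0 °C, 1 h; 10 (3 equiv), −78 to −20 °C, 16 h; then MeOH, pH 7 buffer, 30% H2O2, 0 °C
Reagents that add atoms: none
Why: (−)-Ipc2BCl binds the ketone oxygen and Et3N removes a proton from the C5 methyl group, the only α-position that carries hydrogen (C3 is vinylic), to give the cross-conjugated boron dienolate 11, which adds to the aldehyde carbon of methacrolein through a cyclic six-membered boron-bridged transition state and leaves aldolate 12, cleaved to 13 by buffered H2O2. The closest known reaction type is the Paterson aldol reaction of diisopinocampheylboron enolates of methyl ketones with aldehydes, for which α-branched enals such as methacrolein are usual partners. No ring is closed; the only skeletal bond made is C5–C6, and the isopropenyl group (C7, C8 and the C7 methyl) arrives intact. The new C6 centre is set by the isopinocampheyl ligands alone, since neither partner is chiral: for methyl-ketone enolates the reagent made from (+)-α-pinene is expected to direct attack to the Re face of the aldehyde, which is 6R here, deliberately the epimer needed for the later inversion. The step needs enolisation at one site, 1,2-addition and enantioface selection; the first follows from the substitution pattern of 9, the second from the closed transition state and from the fact that methacrolein cannot enolise, and the third is only moderate for methyl ketones, so the minor 6S antipode is removed after step 8 as a diastereomer. The lactone and the allylic enol ether should tolerate the mild amine-mediated enolisation.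

Step 7
Reactants: 13 4-{[(2E,6R)-6-hydroxy-3,7-dimethyl-4-oxoocta-2,7-dien-1-yl]oxy}-5-methyl-2H-chromen-2-one
Product: 14 4-{[(2E,6R)-3,7-dimethyl-4-oxo-6-(triethylsilyloxy)octa-2,7-dien-1-yl]oxy}-5-methyl-2H-chromen-2-one
Conditions: TESCl, imidazole, DMF, 0 °C
Reagents that add atoms: chlorotriethylsilane, CC[Si](Cl)(CC)CC
Why: Standard silylation of a secondary alcohol keeps the C6 hydroxyl from binding borane in step 8 and allows it to be unmasked later beside a TBS ether.

Step 8
Reactants: 14 4-{[(2E,6R)-3,7-dimethyl-4-oxo-6-(triethylsilyloxy)octa-2,7-dien-1-yl]oxy}-5-methyl-2H-chromen-2-one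
Product: 15 4-{[(2E,4S,6R)-4-hydroxy-3,7-dimethyl-6-(triethylsilyloxy)octa-2,7-dien-1-yl]oxy}-5-methyl-2H-chromen-2-one
Conditions: (R)-2-methyl-CBS-oxazaborolidine (0.3 equiv), catecholborane (2 equiv), toluene, −78 °C; MeOH, then pH 7 buffer
Reagents that add atoms: none
Why: In this Corey–Bakshi–Shibata reduction the α-methylalkenyl group acts as the large and the C5 methylene as the small ketone substituent, so the (R)-catalyst should deliver hydride to give the 4S allylic alcohol under reagent control, catecholborane at −78 °C should not hydroborate the alkenes or reduce the lactone, and material of 6S configuration from step 6 now appears as the (4S,6S) diastereomer to be removed by chromatography.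

Step 9
Reactants: 15 4-{[(2E,4S,6R)-4-hydroxy-3,7-dimethyl-6-(triethylsilyloxy)octa-2,7-dien-1-yl]oxy}-5-methyl-2H-chromen-2-one
Product: 16 4-{[(2E,4S,6R)-4-(tert-butyldimethylsilyloxy)-3,7-dimethyl-6-(triethylsilyloxy)octa-2,7-dien-1-yl]oxy}-5-methyl-2H-chromen-2-one
Conditions: TBSOTf, 2,6-lutidine, CH2Cl2, −78 °C
Reagents that add atoms: tert-butyldimethylsilyl trifluoromethanesulfonate, CC(C)(C)[Si](C)(C)OS(=O)(=O)C(F)(F)F
Why: Silylation with the silyl triflate and a hindered pyridine base protects the allylic C4 hydroxyl at low temperature without disturbing the TES ether.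

Step 10
Reactants: 16 4-{[(2E,4S,6R)-4-(tert-butyldimethylsilyloxy)-3,7-dimethyl-6-(triethylsilyloxy)octa-2,7-dien-1-yl]oxy}-5-methyl-2H-chromen-2-one
Product: 17 4-{[(2E,4S,6R)-4-(tert-butyldimethylsilyloxy)-6-hydroxy-3,7-dimethylocta-2,7-dien-1-yl]oxy}-5-methyl-2H-chromen-2-one
Conditions: PPTS (0.2 equiv), MeOH–CH2Cl2, 0 °C
Reagents that add atoms: none
Why: Acid-catalysed methanolysis cleaves a secondary TES ether much faster than a secondary TBS ether, so only the C6 hydroxyl should be released.

Step 11
Reactants: 17 4-{[(2E,4S,6R)-4-(tert-butyldimethylsilyloxy)-6-hydroxy-3,7-dimethylocta-2,7-dien-1-yl]oxy}-5-methyl-2H-chromen-2-one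
Product: 18 4-{[(2E,4S,6R)-4-(tert-butyldimethylsilyloxy)-6-(methanesulfonyloxy)-3,7-dimethylocta-2,7-dien-1-yl]oxy}-5-methyl-2H-chromen-2-one
Conditions: Ms2O, Et3N, CH2Cl2, −30 °C; cold aqueous work-up, used at once without chromatography
Reagents that add atoms: methanesulfonic anhydride, CS(=O)(=O)OS(C)(=O)=O
Why: O-Sulfonylation leaves the C6–O bond and hence the 6R configuration untouched, and the anhydride (no chloride present) avoids conversion of the allylic mesylate into allylic chlorides.

Step 12
Reactants: 18 4-{[(2E,4S,6R)-4-(tert-butyldimethylsilyloxy)-6-(methanesulfonyloxy)-3,7-dimethylocta-2,7-dien-1-yl]oxy}-5-methyl-2H-chromen-2-one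
Product: 19 4-{[(2E,4S,6S)-4-(tert-butyldimethylsilyloxy)-6-hydroperoxy-3,7-dimethylocta-2,7-dien-1-yl]oxy}-5-methyl-2H-chromen-2-one
Conditions: 50% aq. H2O2 (30 equiv), KOH (3 equiv), THF–MeOH, −10 to 0 °C; pH 5 buffer
Reagents that add atoms: hydrogen peroxide, OO
Why: SN2 displacement of a secondary alkyl methanesulfonate by the hydroperoxide anion, a strong α-effect nucleophile of low basicity, should invert C6 from R to S; the large excess of H2O2 suppresses dialkyl peroxide formation, the low temperature limits SN2' attack, ionisation and elimination, and any lactone opened by base is expected to reclose on the mildly acidic work-up.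

Step 13
Reactants: 19 4-{[(2E,4S,6S)-4-(tert-butyldimethylsilyloxy)-6-hydroperoxy-3,7-dimethylocta-2,7-dien-1-yl]oxy}-5-methyl-2H-chromen-2-one
Product: 20 4-{[(2E,4S,6S)-6-hydroperoxy-4-hydroxy-3,7-dimethylocta-2,7-dien-1-yl]oxy}-5-methyl-2H-chromen-2-one (CNP0307284.1)
Conditions: HF·pyridine, pyridine, THF, 0 °C to rt
Reagents that add atoms: none
Why: Desilylation with buffered HF·pyridine removes the TBS ether under non-basic conditions, which avoids base-induced Kornblum–DeLaMare dehydration of the secondary hydroperoxide and leaves the allylic ether and lactone intact.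

**Compound list**

1 | 1-(2-hydroxy-6-methylphenyl)ethanone | CC(=O)c1c(C)cccc1O | starting material
2 | diethyl carbonate | CCOC(=O)OCC | starting material
3 | ethyl 3-(2-hydroxy-6-methylphenyl)-3-oxopropanoate (sodium salt in the flask) | CCOC(=O)CC(=O)c1c(C)cccc1O | intermediate
4 | 4-hydroxy-5-methyl-2H-chromen-2-one (4-hydroxy-5-methylcoumarin) | Cc1cccc2oc(=O)cc(O)c12 | intermediate
5 | 3-methylbut-2-en-1-ol (prenol) | CC(C)=CCO | starting material
6 | 5-methyl-4-[(3-methylbut-2-en-1-yl)oxy]-2H-chromen-2-one | CC(C)=CCOc1cc(=O)oc2cccc(C)c12 | intermediate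
7 | (2E)-2-methyl-4-[(5-methyl-2-oxo-2H-chromen-4-yl)oxy]but-2-enal | O=C/C(C)=C/COc1cc(=O)oc2cccc(C)c12 | intermediate
8 | 4-{[(2E)-4-hydroxy-3-methylpent-2-en-1-yl]oxy}-5-methyl-2H-chromen-2-one, racemic | CC(O)/C(C)=C/COc1cc(=O)oc2cccc(C)c12 | intermediate
9 | (3E)-3-methyl-5-[(5-methyl-2-oxo-2H-chromen-4-yl)oxy]pent-3-en-2-one | CC(=O)/C(C)=C/COc1cc(=O)oc2cccc(C)c12 | intermediate
10 | methacrolein (2-methylprop-2-enal) | C=C(C)C=O | starting material
11 | 4-({(2E)-4-[(diisopinocampheylboranyl)oxy]-3-methylpenta-2,4-dien-1-yl}oxy)-5-methyl-2H-chromen-2-one, isopinocampheyl groups as in (−)-Ipc2BCl from (+)-α-pinene | C=C(OB([C@@H]1C[C@@H]2C[C@H]([C@H]1C)C2(C)C)[C@@H]1C[C@@H]2C[C@H]([C@H]1C)C2(C)C)/C(C)=C/COc1cc(=O)oc2cccc(C)c12 | intermediate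
12 | O-(diisopinocampheylboranyl) derivative of 13 (boron aldolate, 6R), isopinocampheyl groups as in 11 | C=C(C)[C@H](OB([C@@H]1C[C@@H]2C[C@H]([C@H]1C)C2(C)C)[C@@H]1C[C@@H]2C[C@H]([C@H]1C)C2(C)C)CC(=O)/C(C)=C/COc1cc(=O)oc2cccc(C)c12 | intermediate
13 | 4-{[(2E,6R)-6-hydroxy-3,7-dimethyl-4-oxoocta-2,7-dien-1-yl]oxy}-5-methyl-2H-chromen-2-one | C=C(C)[C@H](O)CC(=O)/C(C)=C/COc1cc(=O)oc2cccc(C)c12 | intermediate
14 | 4-{[(2E,6R)-3,7-dimethyl-4-oxo-6-(triethylsilyloxy)octa-2,7-dien-1-yl]oxy}-5-methyl-2H-chromen-2-one | C=C(C)[C@H](O[Si](CC)(CC)CC)CC(=O)/C(C)=C/COc1cc(=O)oc2cccc(C)c12 | intermediate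
15 | 4-{[(2E,4S,6R)-4-hydroxy-3,7-dimethyl-6-(triethylsilyloxy)octa-2,7-dien-1-yl]oxy}-5-methyl-2H-chromen-2-one | C=C(C)[C@H](O[Si](CC)(CC)CC)C[C@H](O)/C(C)=C/COc1cc(=O)oc2cccc(C)c12 | intermediate
16 | 4-{[(2E,4S,6R)-4-(tert-butyldimethylsilyloxy)-3,7-dimethyl-6-(triethylsilyloxy)octa-2,7-dien-1-yl]oxy}-5-methyl-2H-chromen-2-one | C=C(C)[C@H](O[Si](CC)(CC)CC)C[C@H](O[Si](C)(C)C(C)(C)C)/C(C)=C/COc1cc(=O)oc2cccc(C)c12 | intermediate
17 | 4-{[(2E,4S,6R)-4-(tert-butyldimethylsilyloxy)-6-hydroxy-3,7-dimethylocta-2,7-dien-1-yl]oxy}-5-methyl-2H-chromen-2-one | C=C(C)[C@H](O)C[C@H](O[Si](C)(C)C(C)(C)C)/C(C)=C/COc1cc(=O)oc2cccc(C)c12 | intermediate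
18 | 4-{[(2E,4S,6R)-4-(tert-butyldimethylsilyloxy)-6-(methanesulfonyloxy)-3,7-dimethylocta-2,7-dien-1-yl]oxy}-5-methyl-2H-chromen-2-one | C=C(C)[C@H](OS(C)(=O)=O)C[C@H](O[Si](C)(C)C(C)(C)C)/C(C)=C/COc1cc(=O)oc2cccc(C)c12 | intermediate
19 | 4-{[(2E,4S,6S)-4-(tert-butyldimethylsilyloxy)-6-hydroperoxy-3,7-dimethylocta-2,7-dien-1-yl]oxy}-5-methyl-2H-chromen-2-one | C=C(C)[C@H](C[C@H](O[Si](C)(C)C(C)(C)C)/C(C)=C/COc1cc(=O)oc2cccc(C)c12)OO | intermediate
20 | 4-{[(2E,4S,6S)-6-hydroperoxy-4-hydroxy-3,7-dimethylocta-2,7-dien-1-yl]oxy}-5-methyl-2H-chromen-2-one | C=C(C)[C@H](C[C@H](O)/C(C)=C/COc1cc(=O)oc2cccc(C)c12)OO | target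

**Totals and risks**

Total step count: 13. Longest linear sequence: 13 steps (1 to 20).

Steps most likely to fail:

Step 12 (together with the handling of mesylate 18 from step 11).
- What may go wrong: attack of the peroxide anion at the terminal alkene carbon with allylic shift, ionisation of the allylic sulfonate with loss of configuration, elimination to a diene, further alkylation of the product to a dialkyl peroxide, and opening of the lactone or of the vinylogous ester by the basic peroxide.
- Fallback: set out from alcohol 17 and give up the displacement. A Myers reductive allylic transposition (2-nitrobenzenesulfonylhydrazide, PPh3, DEAD, THF, −30 °C then rt) would pass through the N-allylic 2-nitrobenzenesulfonylhydrazine F1 and the allylic diazene F2. F2 loses N2 by a retro-ene shift to give the prenyl-type alkene 4-{[(2E,4S)-4-(tert-butyldimethylsilyloxy)-3,7-dimethylocta-2,6-dien-1-yl]oxy}-5-methyl-2H-chromen-2-one F3.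
- A Schenck ene photooxygenation of F3 (O2, visible light, tetraphenylporphyrin, CH2Cl2, 0 °C) should take place at the electron-rich C6=C7 alkene, because the C2=C3 alkene is deactivated by two allylic oxygen substituents. It would give 19 together with its 6R epimer F4 and the tertiary hydroperoxide regioisomer F5. 19 would be separated by chromatography, and the route is rejoined at 19. This gives up control at C6 in exchange for well-precedented reactions.

Step 6.
- What may go wrong: insufficient enantioface discrimination by the isopinocampheyl ligands for a methyl-ketone enolate, and sluggish enolisation if the boron chloride is tied up by the lactone carbonyl.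

Step 3.
- What may go wrong: the oxidation stalling at the allylic alcohol, over-oxidation to the acid, and cleavage of the allylic enol ether by selenous acid at 80 °C.
- Fallback: set out from 4 and O-allylate it (allyl bromide, K2CO3, acetone, reflux) to 4-(allyloxy)-5-methyl-2H-chromen-2-one F6. The enal is then built by olefin cross-metathesis of F6 with an excess of methacrolein 10 (second-generation Grubbs catalyst, CH2Cl2, 40 °C), which is expected to give the E-enal 7, where the route is rejoined.

Further compounds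
F1 | step 12 | N-[(3S,5S,6E)-5-(tert-butyldimethylsilyloxy)-2,6-dimethyl-8-[(5-methyl-2-oxo-2H-chromen-4-yl)oxy]octa-1,6-dien-3-yl]-2-nitrobenzenesulfonohydrazide | C=C(C)[C@@H](N(N)S(=O)(=O)c1ccccc1[N+](=O)[O-])C[C@H](O[Si](C)(C)C(C)(C)C)/C(C)=C/COc1cc(=O)oc2cccc(C)c12
F2 | step 12 | 4-{[(2E,4S,6S)-4-(tert-butyldimethylsilyloxy)-6-diazenyl-3,7-dimethylocta-2,7-dien-1-yl]oxy}-5-methyl-2H-chromen-2-one | C=C(C)[C@@H](N=N)C[C@H](O[Si](C)(C)C(C)(C)C)/C(C)=C/COc1cc(=O)oc2cccc(C)c12
F3 | step 12 | 4-{[(2E,4S)-4-(tert-butyldimethylsilyloxy)-3,7-dimethylocta-2,6-dien-1-yl]oxy}-5-methyl-2H-chromen-2-one | CC(C)=CC[C@H](O[Si](C)(C)C(C)(C)C)/C(C)=C/COc1cc(=O)oc2cccc(C)c12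
F4 | step 12 | 4-{[(2E,4S,6R)-4-(tert-butyldimethylsilyloxy)-6-hydroperoxy-3,7-dimethylocta-2,7-dien-1-yl]oxy}-5-methyl-2H-chromen-2-one | C=C(C)[C@@H](C[C@H](O[Si](C)(C)C(C)(C)C)/C(C)=C/COc1cc(=O)oc2cccc(C)c12)OO
F5 | step 12 | 4-{[(2E,4S,5E)-4-(tert-butyldimethylsilyloxy)-7-hydroperoxy-3,7-dimethylocta-2,5-dien-1-yl]oxy}-5-methyl-2H-chromen-2-one | CC(C)(OO)/C=C/[C@H](O[Si](C)(C)C(C)(C)C)/C(C)=C/COc1cc(=O)oc2cccc(C)c12
F6 | step 3 | 4-(allyloxy)-5-methyl-2H-chromen-2-one | C=CCOc1cc(=O)oc2cccc(C)c12
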